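**Retrosynthetic overview** (C-numbers in the text are germacrane numbers; names use IUPAC chain locants)
1. Target 27 ⇐ 26 by one acid step that frees the C14 aldehyde (dioxolane) and the C15 alcohol (silyl ether).
2. 26 ⇐ seco aldehyde 24: the ten-membered carbocycle closes first by a C6–C7 allylboration (organocatalytic, new), and the γ-lactone closes in the same flask.
3. 24 ⇐ ynoate 20 (syn hydroalumination/borylmethylation installs C13) ⇐ enal 13 + dienol 18 by cross-metathesis (C1=C10).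
4. 13 ⇐ ynal 7 + acetal allylboronate 5 (phosphoric acid-catalysed allylboration, C8–C9, sets C8), then esterification with acid 11 (from tiglic acid).
5. 18 ⇐ monosilylated butynediol 14 via vinyl iodide 16 (fixes the C4=C5 geometry) and Negishi coupling.

Assumption: 1, 2, 6, 10, 14, 17 and 21 are taken to be catalogue compounds.

**Step 1**
Reactants: 1 2-bromo-3,3-diethoxyprop-1-ene; 2 2-(chloromethyl)-4,4,5,5-tetramethyl-1,3,2-dioxaborolane
Product: 5 2-[2-(diethoxymethyl)prop-2-en-1-yl]-4,4,5,5-tetramethyl-1,3,2-dioxaborolane, via vinyllithium 3 (not isolated), via boron ate complex 4 (not isolated)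
Conditions: n-butyllithium, Et2O, −78 °C; then 2, −78 °C → rt
Reagents that add atoms: none
Why: bromine–lithium exchange gives the alkenyllithium, which adds to boron and undergoes a 1,2-metallate shift with loss of chloride (Matteson-type homologation of an alkenylmetal with a halomethylboronate) to give the allylboronate.

**Step 2**
Reactants: 6 ethyl 4,4-diethoxybut-2-ynoate
Product: 7 ethyl 4-oxobut-2-ynoate
Conditions: HCO2H/H2O (95:5), rt; used at once
Reagents that add atoms: water (O)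
Why: acid-catalysed acetal hydrolysis; the ynoate ester is stable to acid and the electrophilic ynal is carried straight into step 3.

**Step 3**
Reactants: 7 ethyl 4-oxobut-2-ynoate; 5 2-[2-(diethoxymethyl)prop-2-en-1-yl]-4,4,5,5-tetramethyl-1,3,2-dioxaborolane
Product: 9 ethyl (4R)-6-(diethoxymethyl)-4-hydroxyhept-6-en-2-ynoate, via pinacol borate 8 (not isolated)
Conditions: (R)-TRIP [3,3′-bis(2,4,6-triisopropylphenyl)-BINOL hydrogen phosphate] (5 mol%), 4 Å MS, toluene, −40 °C; aqueous work-up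
Reagents that add atoms: none
Why: chiral phosphoric acid-catalysed allylboration through a closed chair transition state (the acid hydrogen-bonds the pseudo-axial boronate oxygen and the formyl hydrogen) delivers the allyl group to one face of the ynal and sets C8 as R, the first stereocentre; the (R)-catalyst is chosen by analogy with aryl and alkenyl aldehydes.

**Step 4**
Reactants: 10 tiglic acid [(2E)-2-methylbut-2-enoic acid]
Product: 11 (2S)-2-methylbutanoic acid
Conditions: Ru(OAc)2[(S)-H8-BINAP] (0.5 mol%), H2 (2 atm), MeOH, 20 °C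
Reagents that add atoms: none
Why: carboxylate-directed asymmetric hydrogenation of the trisubstituted alkene sets the acyl α-stereocentre as S.

**Step 5**
Reactants: 9 ethyl (4R)-6-(diethoxymethyl)-4-hydroxyhept-6-en-2-ynoate; 11 (2S)-2-methylbutanoic acid
Product: 13 ethyl (4R)-6-formyl-4-{[(2S)-2-methylbutanoyl]oxy}hept-6-en-2-ynoate, via acylated acetal 12 (not isolated)
Conditions: EDC·HCl, DMAP (10 mol%), CH2Cl2, 0 °C; then 1 M aq. HCl, THF, rt
Reagents that add atoms: water (O)
Why: Steglich esterification leaves the C8–O bond untouched (retention) and installs the final ester so no protecting group is needed at O8, then the α,β-unsaturated acetal is hydrolysed to the 2-substituted acrolein; minor diastereomers from imperfect ee of 9 or 11 are removed here by chromatography.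

**Step 6**
Reactants: 14 4-{[tert-butyl(dimethyl)silyl]oxy}but-2-yn-1-ol
Product: 16 (2Z)-4-{[tert-butyl(dimethyl)silyl]oxy}-3-iodobut-2-en-1-ol, via cyclic alkenylaluminate 15 (not isolated)
Conditions: NaAlH2(OCH2CH2OMe)2, Et2O, 0 °C; then I2, THF, −78 °C
Reagents that add atoms: iodine (II)
Why: hydroxyl-directed trans-hydroalumination of the propargylic alcohol puts aluminium on the distal carbon cis to CH2OH, and iodination with retention gives the Z vinyl iodide.

**Step 7**
Reactants: 16 (2Z)-4-{[tert-butyl(dimethyl)silyl]oxy}-3-iodobut-2-en-1-ol; 17 but-3-en-1-ylzinc bromide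
Product: 18 (2E)-3-({[tert-butyl(dimethyl)silyl]oxy}methyl)hepta-2,6-dien-1-ol
Conditions: Pd(PPh3)4 (5 mol%), 17 (2.5 equiv), THF, 40 °C
Reagents that add atoms: none
Why: Negishi sp2–sp3 coupling with retention of olefin geometry places the butenyl chain (C3) cis to CH2OH (C6), which is the ring-cis C4=C5 geometry of the target.

**Step 8**
Reactants: 13 ethyl (4R)-6-formyl-4-{[(2S)-2-methylbutanoyl]oxy}hept-6-en-2-ynoate; 18 (2E)-3-({[tert-butyl(dimethyl)silyl]oxy}methyl)hepta-2,6-dien-1-ol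
Product: 19 ethyl (4R,6E,10E)-10-({[tert-butyl(dimethyl)silyl]oxy}methyl)-6-formyl-12-hydroxy-4-{[(2S)-2-methylbutanoyl]oxy}dodeca-6,10-dien-2-ynoate
Conditions: RuCl2(=CH-C6H4-2-OiPr)(H2IMes) (Hoveyda–Grubbs second-generation catalyst, 10 mol%), 1,4-benzoquinone (10 mol%), 18 (2 equiv), CH2Cl2, 40 °C
Reagents that add atoms: none
Why: olefin cross-metathesis of a 2-substituted acrolein with a terminal alkene gives the thermodynamic E enal (CHO trans to C2, so C2 is cis to C9 as in the ring); the trisubstituted alkene of 18 and the internal electron-poor alkyne are poor metathesis substrates.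

**Step 9**
Reactants: 19 ethyl (4R,6E,10E)-10-({[tert-butyl(dimethyl)silyl]oxy}methyl)-6-formyl-12-hydroxy-4-{[(2S)-2-methylbutanoyl]oxy}dodeca-6,10-dien-2-ynoate
Product: 20 ethyl (4R,6E,10E)-10-({[tert-butyl(dimethyl)silyl]oxy}methyl)-6-(1,3-dioxolan-2-yl)-12-hydroxy-4-{[(2S)-2-methylbutanoyl]oxy}dodeca-6,10-dien-2-ynoate
Conditions: (Me3SiOCH2)2, Me3SiOTf (5 mol%), CH2Cl2, −78 → −20 °C; aqueous NaHCO3 then brief aqueous citric acid wash
Reagents that add atoms: 1,2-bis(trimethylsilyloxy)ethane (C[Si](C)(C)OCCO[Si](C)(C)C)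
Why: Noyori acetalisation masks the C14 enal as a robust dioxolane without olefin migration, so that the allylboronate made next cannot close a five-membered ring onto C14; silyl ether, esters and ynoate are inert and a transient O–SiMe3 on the primary alcohol is lost in the work-up.

**Step 10**
Reactants: 20 ethyl (4R,6E,10E)-10-({[tert-butyl(dimethyl)silyl]oxy}methyl)-6-(1,3-dioxolan-2-yl)-12-hydroxy-4-{[(2S)-2-methylbutanoyl]oxy}dodeca-6,10-dien-2-ynoate; 21 2-(iodomethyl)-4,4,5,5-tetramethyl-1,3,2-dioxaborolane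
Product: 23 ethyl (2Z,4R,6E,10E)-10-({[tert-butyl(dimethyl)silyl]oxy}methyl)-6-(1,3-dioxolan-2-yl)-12-hydroxy-4-{[(2S)-2-methylbutanoyl]oxy}-2-[(4,4,5,5-tetramethyl-1,3,2-dioxaborolan-2-yl)methyl]dodeca-2,6,10-trienoate, via alkenylalane 22 (not isolated)
Conditions: iBu2AlH (2.3 equiv), HMPA, THF, 0 °C; then 21, 0 °C → rt; aqueous potassium sodium tartrate/NaHCO3
Reagents that add atoms: none
Why: conjugate syn hydroalumination of the ynoate by the iBu2AlH–HMPA complex (unreactive toward the saturated ester) puts H on C7 and Al on C11 cis to each other, and C-alkylation of the alkenylalane with the α-halo boronate with retention places CH2B (C13) trans to C8.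

**Step 11**
Reactants: 23 ethyl (2Z,4R,6E,10E)-10-({[tert-butyl(dimethyl)silyl]oxy}methyl)-6-(1,3-dioxolan-2-yl)-12-hydroxy-4-{[(2S)-2-methylbutanoyl]oxy}-2-[(4,4,5,5-tetramethyl-1,3,2-dioxaborolan-2-yl)methyl]dodeca-2,6,10-trienoate
Product: 24 ethyl (2Z,4R,6E,10E)-10-({[tert-butyl(dimethyl)silyl]oxy}methyl)-6-(1,3-dioxolan-2-yl)-4-{[(2S)-2-methylbutanoyl]oxy}-12-oxo-2-[(4,4,5,5-tetramethyl-1,3,2-dioxaborolan-2-yl)methyl]dodeca-2,6,10-trienoate
Conditions: MnO2 (20 equiv), CH2Cl2, rt; filtered and used directly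
Reagents that add atoms: none
Why: MnO2 oxidises only the allylic primary alcohol to the C6 enal, and the ester-deactivated allylboronate does not add to it at room temperature without an acid catalyst.

**Step 12**
Reactants: 24 ethyl (2Z,4R,6E,10E)-10-({[tert-butyl(dimethyl)silyl]oxy}methyl)-6-(1,3-dioxolan-2-yl)-4-{[(2S)-2-methylbutanoyl]oxy}-12-oxo-2-[(4,4,5,5-tetramethyl-1,3,2-dioxaborolan-2-yl)methyl]dodeca-2,6,10-trienoate
Product: 26 (6R,7R,8R)-15-{[tert-butyl(dimethyl)silyl]oxy}-14,14-(ethane-1,2-diyldioxy)-8-{[(2S)-2-methylbutanoyl]oxy}germacra-1(10),4,11(13)-trien-12,6-olide, via macrocyclic borate 25 (not isolated)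
Conditions: (S)-TRIP (10 mol%), 4 Å MS, toluene (1 mM), 40 °C; then TsOH·H2O (5 mol%), rt
Reagents that add atoms: none
Why: Proposed new method: a chiral phosphoric acid-catalysed macrocyclising allylboration of a 2-alkoxycarbonyl allylboronate onto a tethered enal has not been described; the acid hydrogen-bonds the pseudo-axial boronate oxygen while its phosphoryl oxygen binds the formyl hydrogen, which accelerates the sluggish ester-bearing boronate and selects the aldehyde face [(S)-catalyst predicted from the intermolecular model to give 6R], and the closed chair transition state with C5 and C8 both equatorial (C8 trans to CH2B in 24) gives the anti adduct, so C6 and C7 (6R,7S in 25) and the ten-membered ring form together and the O6 borate then lactonises onto the C12 ester to the trans-fused α-methylene lactone; the closest known reactions are the phosphoric acid-catalysed intermolecular allylboration of aldehydes with pinacol allylboronates and the Brønsted or Lewis acid-accelerated allylboration with 2-alkoxycarbonyl allylboronates.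

**Step 13**
Reactants: 26 (6R,7R,8R)-15-{[tert-butyl(dimethyl)silyl]oxy}-14,14-(ethane-1,2-diyldioxy)-8-{[(2S)-2-methylbutanoyl]oxy}germacra-1(10),4,11(13)-trien-12,6-olide
Product: 27 (6R,7R,8R)-15-hydroxy-8-{[(2S)-2-methylbutanoyl]oxy}-14-oxogermacra-1(10),4,11(13)-trien-12,6-olide (CNP0168859.6)
Conditions: 1 M aq. HCl, THF, rt
Reagents that add atoms: water (O)
Why: mild aqueous acid hydrolyses the conjugated dioxolane and the primary allylic silyl ether in one operation without touching the α-methylene lactone, the ester or the stereocentres.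

**Compound list**
1 | 2-bromo-3,3-diethoxyprop-1-ene | C=C(Br)C(OCC)OCC | starting material
2 | 2-(chloromethyl)-4,4,5,5-tetramethyl-1,3,2-dioxaborolane | ClCB1OC(C)(C)C(C)(C)O1 | starting material
3 | (3,3-diethoxyprop-1-en-2-yl)lithium | [Li]C(=C)C(OCC)OCC | intermediate
4 | lithium (chloromethyl)(3,3-diethoxyprop-1-en-2-yl)(pinacolato)borate | [Li+].ClC[B-]1(OC(C)(C)C(C)(C)O1)C(=C)C(OCC)OCC | intermediate
5 | 2-[2-(diethoxymethyl)prop-2-en-1-yl]-4,4,5,5-tetramethyl-1,3,2-dioxaborolane | C=C(CB1OC(C)(C)C(C)(C)O1)C(OCC)OCC | intermediate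
6 | ethyl 4,4-diethoxybut-2-ynoate | CCOC(=O)C#CC(OCC)OCC | starting material
7 | ethyl 4-oxobut-2-ynoate | CCOC(=O)C#CC=O | intermediate
8 | ethyl (4R)-6-(diethoxymethyl)-4-[(4,4,5,5-tetramethyl-1,3,2-dioxaborolan-2-yl)oxy]hept-6-en-2-ynoate | CCOC(=O)C#C[C@H](OB1OC(C)(C)C(C)(C)O1)CC(=C)C(OCC)OCC | intermediate
9 | ethyl (4R)-6-(diethoxymethyl)-4-hydroxyhept-6-en-2-ynoate | CCOC(=O)C#C[C@H](O)CC(=C)C(OCC)OCC | intermediate
10 | tiglic acid [(2E)-2-methylbut-2-enoic acid] | C/C=C(\C)C(=O)O | starting material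
11 | (2S)-2-methylbutanoic acid | CC[C@H](C)C(=O)O | intermediate
12 | ethyl (4R)-6-(diethoxymethyl)-4-{[(2S)-2-methylbutanoyl]oxy}hept-6-en-2-ynoate | CCOC(=O)C#C[C@H](OC(=O)[C@@H](C)CC)CC(=C)C(OCC)OCC | intermediate
13 | ethyl (4R)-6-formyl-4-{[(2S)-2-methylbutanoyl]oxy}hept-6-en-2-ynoate | CCOC(=O)C#C[C@H](OC(=O)[C@@H](C)CC)CC(=C)C=O | intermediate
14 | 4-{[tert-butyl(dimethyl)silyl]oxy}but-2-yn-1-ol | OCC#CCO[Si](C)(C)C(C)(C)C | starting material
15 | sodium cyclic alkenylaluminate (five-membered O–Al–C ring; two 2-methoxyethoxy groups on Al) | [Na+].COCCO[Al-]1(OCCOC)OCC=C1CO[Si](C)(C)C(C)(C)C | intermediate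
16 | (2Z)-4-{[tert-butyl(dimethyl)silyl]oxy}-3-iodobut-2-en-1-ol | OC/C=C(\I)CO[Si](C)(C)C(C)(C)C | intermediate
17 | but-3-en-1-ylzinc bromide | C=CCC[Zn]Br | starting material
18 | (2E)-3-({[tert-butyl(dimethyl)silyl]oxy}methyl)hepta-2,6-dien-1-ol | OC/C=C(\CCC=C)CO[Si](C)(C)C(C)(C)C | intermediate
19 | ethyl (4R,6E,10E)-10-({[tert-butyl(dimethyl)silyl]oxy}methyl)-6-formyl-12-hydroxy-4-{[(2S)-2-methylbutanoyl]oxy}dodeca-6,10-dien-2-ynoate | CCOC(=O)C#C[C@H](OC(=O)[C@@H](C)CC)C/C(C=O)=C\CC/C(CO[Si](C)(C)C(C)(C)C)=C\CO | intermediate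
20 | ethyl (4R,6E,10E)-10-({[tert-butyl(dimethyl)silyl]oxy}methyl)-6-(1,3-dioxolan-2-yl)-12-hydroxy-4-{[(2S)-2-methylbutanoyl]oxy}dodeca-6,10-dien-2-ynoate | CCOC(=O)C#C[C@H](OC(=O)[C@@H](C)CC)C/C(C1OCCO1)=C\CC/C(CO[Si](C)(C)C(C)(C)C)=C\CO | intermediate
21 | 2-(iodomethyl)-4,4,5,5-tetramethyl-1,3,2-dioxaborolane | ICB1OC(C)(C)C(C)(C)O1 | starting material
22 | 2-(diisobutylalanyl) alkenylalane of 20 (H on C3 cis to Al; O12 as diisobutylaluminium alkoxide) | CCOC(=O)/C([Al](CC(C)C)CC(C)C)=C\[C@H](OC(=O)[C@@H](C)CC)C/C(C1OCCO1)=C\CC/C(CO[Si](C)(C)C(C)(C)C)=C\CO[Al](CC(C)C)CC(C)C | intermediate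
23 | ethyl (2Z,4R,6E,10E)-10-({[tert-butyl(dimethyl)silyl]oxy}methyl)-6-(1,3-dioxolan-2-yl)-12-hydroxy-4-{[(2S)-2-methylbutanoyl]oxy}-2-[(4,4,5,5-tetramethyl-1,3,2-dioxaborolan-2-yl)methyl]dodeca-2,6,10-trienoate | CCOC(=O)/C(CB1OC(C)(C)C(C)(C)O1)=C\[C@H](OC(=O)[C@@H](C)CC)C/C(C2OCCO2)=C\CC/C(CO[Si](C)(C)C(C)(C)C)=C\CO | intermediate
24 | ethyl (2Z,4R,6E,10E)-10-({[tert-butyl(dimethyl)silyl]oxy}methyl)-6-(1,3-dioxolan-2-yl)-4-{[(2S)-2-methylbutanoyl]oxy}-12-oxo-2-[(4,4,5,5-tetramethyl-1,3,2-dioxaborolan-2-yl)methyl]dodeca-2,6,10-trienoate | CCOC(=O)/C(CB1OC(C)(C)C(C)(C)O1)=C\[C@H](OC(=O)[C@@H](C)CC)C/C(C2OCCO2)=C\CC/C(CO[Si](C)(C)C(C)(C)C)=C\C=O | intermediate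
25 | ten-membered carbocyclic borate: ethyl 2-substituted acrylate on C7 with O6–Bpin (6R,7S,8R; C14 dioxolane; C15 silyl ether; both ring alkenes cis in the ring) | CCOC(=O)C(=C)[C@H]1[C@H](OB2OC(C)(C)C(C)(C)O2)/C=C(/CO[Si](C)(C)C(C)(C)C)CC/C=C(/C3OCCO3)C[C@H]1OC(=O)[C@@H](C)CC | intermediate
26 | (6R,7R,8R)-15-{[tert-butyl(dimethyl)silyl]oxy}-14,14-(ethane-1,2-diyldioxy)-8-{[(2S)-2-methylbutanoyl]oxy}germacra-1(10),4,11(13)-trien-12,6-olide (trans-fused lactone; both ring alkenes cis in the ring) | C=C1C(=O)O[C@@H]2/C=C(/CO[Si](C)(C)C(C)(C)C)CC/C=C(/C3OCCO3)C[C@@H](OC(=O)[C@@H](C)CC)[C@@H]12 | intermediate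
27 | (6R,7R,8R)-15-hydroxy-8-{[(2S)-2-methylbutanoyl]oxy}-14-oxogermacra-1(10),4,11(13)-trien-12,6-olide (CNP0168859.6) | C=C1C(=O)O[C@@H]2/C=C(/CO)CC/C=C(/C=O)C[C@@H](OC(=O)[C@@H](C)CC)[C@@H]12 | target

**Step count and risks**
Total step count: 13. Longest linear sequence: 9 steps (6 → 7 → 9 → 13 → 19 → 20 → 23 → 24 → 26 → 27).

Most likely to fail, step 12 (the new macrocyclising allylboration): the ester-bearing boronate may be too slow under phosphoric acid catalysis, the catalyst may be mismatched with the resident C8 centre, or oligomers may form. A more acidic N-triflyl phosphoramide analogue would be tried first. The fallback with known chemistry sets out from 23 and comes back at 26. The C–B bond of 23 is oxidised with NaBO3·4H2O (THF/H2O, 0 °C) to the 2-(hydroxymethyl) diol F1. MnO2 (CH2Cl2, 0 °C) oxidises only the electron-rich allylic alcohol to the 2-(hydroxymethyl) enal F2. CBr4/PPh3 (CH2Cl2, −20 °C) gives the 2-(bromomethyl) enal F3. F3 is closed with CrCl2 (THF, high dilution, 0 °C → rt) in the established Barbier-type cyclisation of ω-formyl 2-(bromomethyl)-2-alkenoates; this is anti-selective through the equilibrating allylchromium and lactonises on acidic work-up to 26, with C7/C8 selectivity then under substrate control.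

Second, step 10 (hydroalumination/borylmethylation): the saturated ester may be reduced, or the alkenylalane may lose its geometry before alkylation. The fallback sets out from 20 and comes back at 23. Pd(PPh3)4-catalysed syn hydrostannation with Bu3SnH (THF, 0 °C) gives the 2-(tributylstannyl) enoate F4. I2 (CH2Cl2, 0 °C) gives the 2-iodo enoate F5 with retention. Pd(PPh3)4-catalysed Negishi coupling of F5 with iodo[(pinacolatoboryl)methyl]zinc F6 (made from 21 and Zn dust in THF) gives 23 with CH2B trans to C8.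

Third, step 8 (cross-metathesis): the hindered 2-substituted acrolein may react slowly with a precious partner, or the ynoate may divert the catalyst. The fallback sets out from 13 and comes back at 20, and moves the fragment union from C1=C10 to the C3–C4 bond. Metathesis of 13 with cheap 4-iodobut-1-ene (10 equiv, same catalyst) gives ethyl (4R,6E)-6-formyl-9-iodo-4-{[(2S)-2-methylbutanoyl]oxy}non-6-en-2-ynoate F7. Acetalisation as in step 9 gives ethyl (4R,6E)-6-(1,3-dioxolan-2-yl)-9-iodo-4-{[(2S)-2-methylbutanoyl]oxy}non-6-en-2-ynoate F8. Zn dust/LiCl (THF, rt) gives the alkylzinc iodide of F8 F9. Pd(PPh3)4-catalysed Negishi coupling of F9 with vinyl iodide 16 gives 20 directly, so step 7 is not needed.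

**Further compounds**
F1 | step 12 | 2-(hydroxymethyl) diol (CH2OH for CH2Bpin in 23) | CCOC(=O)/C(CO)=C\[C@H](OC(=O)[C@@H](C)CC)C/C(C1OCCO1)=C\CC/C(CO[Si](C)(C)C(C)(C)C)=C\CO
F2 | step 12 | 2-(hydroxymethyl) enal (C6 aldehyde of F1) | CCOC(=O)/C(CO)=C\[C@H](OC(=O)[C@@H](C)CC)C/C(C1OCCO1)=C\CC/C(CO[Si](C)(C)C(C)(C)C)=C\C=O
F3 | step 12 | 2-(bromomethyl) enal (allylic bromide of F2) | CCOC(=O)/C(CBr)=C\[C@H](OC(=O)[C@@H](C)CC)C/C(C1OCCO1)=C\CC/C(CO[Si](C)(C)C(C)(C)C)=C\C=O
F4 | step 10 | 2-(tributylstannyl) enoate (H and SnBu3 added syn to the ynoate of 20) | CCOC(=O)/C([Sn](CCCC)(CCCC)CCCC)=C\[C@H](OC(=O)[C@@H](C)CC)C/C(C1OCCO1)=C\CC/C(CO[Si](C)(C)C(C)(C)C)=C\CO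
F5 | step 10 | 2-iodo enoate (iodide of F4) | CCOC(=O)/C(I)=C\[C@H](OC(=O)[C@@H](C)CC)C/C(C1OCCO1)=C\CC/C(CO[Si](C)(C)C(C)(C)C)=C\CO
F6 | step 10 | iodo[(pinacolatoboryl)methyl]zinc | I[Zn]CB1OC(C)(C)C(C)(C)O1
F7 | step 8 | ethyl (4R,6E)-6-formyl-9-iodo-4-{[(2S)-2-methylbutanoyl]oxy}non-6-en-2-ynoate | CCOC(=O)C#C[C@H](OC(=O)[C@@H](C)CC)C/C(C=O)=C\CCI
F8 | step 8 | ethyl (4R,6E)-6-(1,3-dioxolan-2-yl)-9-iodo-4-{[(2S)-2-methylbutanoyl]oxy}non-6-en-2-ynoate | CCOC(=O)C#C[C@H](OC(=O)[C@@H](C)CC)C/C(C1OCCO1)=C\CCI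
F9 | step 8 | alkylzinc iodide of F8 | CCOC(=O)C#C[C@H](OC(=O)[C@@H](C)CC)C/C(C1OCCO1)=C\CC[Zn]I
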